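**Plan**

- Retrosynthesis: the polyene is cut at C11=C12 and C11'=C12' (two Wittig reactions on the C10 dialdehyde 20; the 7',8'-dihydro-ψ half is a farnesyl unit). The C15 salt 17 is traced through (R)-α-ionone 15 to the vinyl ring 13 (C7=C8 by cross-metathesis). Last, the ε-ring is opened at C2–C3 and C5–C6 together.
- Enabling feature: in ring C1–C6, C6 is a doubly allylic CH between ring C4=C5 and chain C7=C8, and C2 is a CH2 on the quaternary C1. So C3–C4=C5(CH3) can be a (Z)-3-bromobut-2-enyl unit, an allylic electrophile at C3 and a vinylic electrophile at C5. It meets an α-sulfonyl carboxylate at C2 and an allylsilane C6=C7–C8.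
- Forward: 1 gives acid 5 (C2, C1, C6–C8); an ester tether to bromo alcohol 8 and sulfonylation give 10; one palladium operation (loss of CO2, then of silicon) closes the ring to 12. Desulfonylation, cross-metathesis, vinyl addition and phosphonium formation give 17; 19 + 20 give aldehyde 21; 17 + 21 give the target.
- Stereochemistry: C6 (R) comes from ligand-controlled enantioface selection in the 6-exo carbopalladation of step 7. The E double bonds come from cross-metathesis, allylic transposition and Wittig reactions with equilibration; the two E bonds of the farnesyl part are bought.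

Key step: step 7

Remark: (S)-BINAP stands for whichever enantiomer of the ligand leads to the 6R series; the sense of induction has to be assigned by experiment on 15, and the antipodal ligand serves equally.

**Route**

Step 1
Reactants: 1 methyl 3,3-dimethylpent-4-enoate
Product: 3 methyl 3,3-dimethyl-4-oxobutanoate, via ozonide 2 (not isolated)
Conditions: O3, CH2Cl2, −78 °C; then Me2S, −78 → 25 °C
Reagents that add atoms: ozone, [O-][O+]=O
Why: Ozonolysis with reductive work-up cleaves the only C=C bond and leaves a non-enolisable aldehyde on the quaternary carbon that becomes C1.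

Step 2
Reactants: 3 methyl 3,3-dimethyl-4-oxobutanoate
Product: 4 methyl (4Z)-3,3-dimethyl-6-(trimethylsilyl)hex-4-enoate
Conditions: Ph3PCH3Br, NaN(SiMe3)2, THF, 0 °C; Me3SiCH2I, 25 °C; NaN(SiMe3)2, −78 °C; then 3, −78 → 25 °C
Reagents that add atoms: methyltriphenylphosphonium bromide, C[P+](c1ccccc1)(c1ccccc1)c1ccccc1.[Br-]; (iodomethyl)trimethylsilane, C[Si](C)(C)CI
Why: Wittig olefination with the non-stabilised β-silyl ylide, built in the flask from methylenetriphenylphosphorane and Me3SiCH2I, is expected to give the (Z)-allylsilane (kinetic cis-oxaphosphetane, sodium base, hindered aldehyde), the methyl ester not being attacked at −78 °C.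

Step 3
Reactants: 4 methyl (4Z)-3,3-dimethyl-6-(trimethylsilyl)hex-4-enoate
Product: 5 (4Z)-3,3-dimethyl-6-(trimethylsilyl)hex-4-enoic acid
Conditions: LiOH·H2O, THF/MeOH/H2O, 40 °C; then 1 M HCl, 0 °C (brief)
Reagents that add atoms: lithium hydroxide, [Li+].[OH-]
Why: Saponification of the methyl ester does not touch the base-stable allylsilane, and the cold, brief acidification avoids protodesilylation.

Step 4
Reactants: 6 but-2-yn-1-ol
Product: 8 (2Z)-3-bromobut-2-en-1-ol, via cyclic alkenylalanate 7 (not isolated)
Conditions: NaAlH2(OCH2CH2OMe)2, Et2O, 0 → 25 °C; then NBS, −78 °C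
Reagents that add atoms: N-bromosuccinimide, O=C1CCC(=O)N1Br
Why: Hydroxyl-directed trans-hydroalumination of the propargylic alcohol places aluminium at C3 in alanate 7, and bromodealumination with retention fixes the Z geometry (bromine cis to CH2OH) that the later ring closure needs.

Step 5
Reactants: 5 (4Z)-3,3-dimethyl-6-(trimethylsilyl)hex-4-enoic acid; 8 (2Z)-3-bromobut-2-en-1-ol
Product: 9 (2Z)-3-bromobut-2-en-1-yl (4Z)-3,3-dimethyl-6-(trimethylsilyl)hex-4-enoate
Conditions: EDC·HCl, DMAP (cat.), CH2Cl2, 0 → 25 °C
Reagents that add atoms: none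
Why: Carbodiimide (Steglich-type) esterification joins the two halves through an ester whose carboxyl carbon is later lost as CO2.

Step 6
Reactants: 9 (2Z)-3-bromobut-2-en-1-yl (4Z)-3,3-dimethyl-6-(trimethylsilyl)hex-4-enoate
Product: 10 (2Z)-3-bromobut-2-en-1-yl (2RS,4Z)-3,3-dimethyl-2-(phenylsulfonyl)-6-(trimethylsilyl)hex-4-enoate
Conditions: LiN(iPr)2 (2.1 equiv), THF, −78 °C; PhSO2F, −78 → −40 °C; AcOH
Reagents that add atoms: benzenesulfonyl fluoride, O=S(=O)(F)c1ccccc1
Why: C-Sulfonylation of the lithium ester enolate with a sulfonyl fluoride (which, unlike the chloride, does not halogenate) installs the carbanion-stabilising group at the future C2, the second equivalent of base holding the acidic product as its anion until the quench.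

Step 7
Reactants: 10 (2Z)-3-bromobut-2-en-1-yl (2RS,4Z)-3,3-dimethyl-2-(phenylsulfonyl)-6-(trimethylsilyl)hex-4-enoate
Product: 12 {[(1RS,3S)-3-ethenyl-2,2,4-trimethylcyclohex-4-en-1-yl]sulfonyl}benzene, via open-chain bromoalkenyl sulfone 11 (not isolated)
Conditions: Pd2(dba)3·CHCl3 (5 mol%), (S)-BINAP (12 mol%), Ag3PO4 (1.2 equiv), DMF, 25 → 80 °C
Reagents that add atoms: none
Why: Proposed new method: zerovalent palladium carrying BINAP should first ionise the allylic C–O bond of 10, the α-sulfonyl carboxylate then loses CO2 and the sulfone-stabilised carbanion attacks the unsubstituted CH2 terminus of the η3-allyl ligand to form C2–C3 and the bromoalkene 11 (decarboxylative Tsuji–Trost allylation; closest known type: decarboxylative allylation of allyl α-sulfonyl acetates), after which the same catalyst inserts into the C–Br bond, Ag3PO4 removes bromide, and the cationic alkenylpalladium species adds syn across the allylsilane double bond and loses the silyl group to form C5–C6 and the vinyl group (closest known type: silane-terminated asymmetric Heck cyclisation). The only ring formed is the six-membered carbocycle, closed by 6-exo-trig carbopalladation. The stereocentre at C6 is created in that carbopalladation and is controlled by the chiral diphosphine on cationic palladium, which selects the enantioface of the (Z)-allylsilane; the sulfone-bearing carbon is racemic and is erased in step 8. The step needs allylation at C3 and not at the bromine-bearing terminus (steric and electronic bias of the bromo, methyl-substituted terminus), retention of the Z bromoalkene (no σ-bonding of palladium at that tertiary terminus, hence no syn–anti exchange), 6-exo and not 7-endo closure (four-atom tether), and termination by loss of silicon and not of the C6 hydrogen (β-silyl group on C8 and the halide-free cationic pathway). The new element is the merger of the two palladium cycles in one flask; each half is precedented separately, and loss of CO2 makes the first half irreversible.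

Step 8
Reactants: 12 {[(1RS,3S)-3-ethenyl-2,2,4-trimethylcyclohex-4-en-1-yl]sulfonyl}benzene
Product: 13 (6R)-6-ethenyl-1,5,5-trimethylcyclohex-1-ene
Conditions: Na(Hg) (6% Na), Na2HPO4, MeOH/THF, −20 → 0 °C
Reagents that add atoms: none
Why: Reductive desulfonylation by electron transfer replaces C–S by C–H, which removes the helper group and its stereocentre without touching the skipped diene or C6 (the descriptor changes from S to R only because the sulfonyl group no longer sets the priorities).

Step 9
Reactants: 13 (6R)-6-ethenyl-1,5,5-trimethylcyclohex-1-ene; 14 but-3-en-2-one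
Product: 15 (R)-α-ionone, (3E)-4-[(1R)-2,6,6-trimethylcyclohex-2-en-1-yl]but-3-en-2-one
Conditions: second-generation Hoveyda–Grubbs catalyst, RuCl2(H2IMes)(=CH-C6H4-2-OiPr) (5 mol%), 14 (5 equiv), 1,4-benzoquinone (10 mol%), CH2Cl2, 40 °C
Reagents that add atoms: none
Why: Olefin cross-metathesis of the monosubstituted vinyl group with the electron-poor enone partner should give the E enone, the trisubstituted ring alkene being inert and benzoquinone suppressing ruthenium hydride double-bond migration.

Step 10
Reactants: 15 (R)-α-ionone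
Product: 16 (1E,3RS)-3-methyl-1-[(1R)-2,6,6-trimethylcyclohex-2-en-1-yl]penta-1,4-dien-3-ol
Conditions: CH2=CHMgBr, THF, −20 → 0 °C; aq. NH4Cl
Reagents that add atoms: vinylmagnesium bromide, C=C[Mg]Br
Why: 1,2-Addition of the vinyl Grignard reagent to the ketone gives the tertiary bis-allylic alcohol, whose new stereocentre is lost in the next step.

Step 11
Reactants: 16 (1E,3RS)-3-methyl-1-[(1R)-2,6,6-trimethylcyclohex-2-en-1-yl]penta-1,4-dien-3-ol
Product: 17 {(2E,4E)-3-methyl-5-[(1R)-2,6,6-trimethylcyclohex-2-en-1-yl]penta-2,4-dien-1-yl}triphenylphosphonium bromide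
Conditions: Ph3P·HBr, MeOH, 0 → 25 °C
Reagents that add atoms: triphenylphosphine hydrobromide, [PH+](c1ccccc1)(c1ccccc1)c1ccccc1.[Br-]
Why: Acid-promoted ionisation of the tertiary alcohol to the pentadienyl cation and capture by triphenylphosphine at the unhindered terminus (allylic transposition) gives the conjugated E,E salt, the standard entry to C15 Wittig salts of the ionone series.

Step 12
Reactants: 18 (2E,6E)-farnesyl bromide
Product: 19 [(2E,6E)-3,7,11-trimethyldodeca-2,6,10-trien-1-yl]triphenylphosphonium bromide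
Conditions: PPh3, toluene, 25 °C, dark
Reagents that add atoms: triphenylphosphine, P(c1ccccc1)(c1ccccc1)c1ccccc1
Why: SN2 quaternisation of triphenylphosphine by the primary allylic bromide keeps both trisubstituted E double bonds.

Step 13
Reactants: 19 farnesyltriphenylphosphonium bromide; 20 (2E,4E,6E)-2,7-dimethylocta-2,4,6-trienedial
Product: 21 (2E,4E,6E,8E,10E,14E)-2,7,11,15,19-pentamethylicosa-2,4,6,8,10,14,18-heptaenal
Conditions: NaOMe, CH2Cl2/MeOH, 0 °C, 20 in excess (3 equiv); then I2 (cat.), heptane, 25 °C, daylight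
Reagents that add atoms: none
Why: Wittig olefination of the allylic ylide generated in the presence of excess dialdehyde favours mono-olefination, and iodine-catalysed equilibration should convert the new disubstituted double bond to the E isomer.

Step 14
Reactants: 17 C15 phosphonium bromide; 21 C25 aldehyde
Product: 22 (6R)-7',8'-dihydro-ε,ψ-carotene (α-zeacarotene, CNP0213990.1)
Conditions: NaOMe, CH2Cl2/MeOH, 0 → 25 °C, Ar, dark; then heptane, reflux, crystallisation
Reagents that add atoms: none
Why: The final Wittig olefination joins the C15 ylide and the C25 aldehyde at C11=C12, and thermal equilibration with crystallisation is expected to deliver the all-E polyene, C6 being untouched because the ylide does not acidify it.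

**Compound list**

1 | methyl 3,3-dimethylpent-4-enoate | COC(=O)CC(C)(C)C=C | starting material
2 | methyl 3-methyl-3-(1,2,4-trioxolan-3-yl)butanoate (ozonide, not isolated) | COC(=O)CC(C)(C)C1OCOO1 | intermediate
3 | methyl 3,3-dimethyl-4-oxobutanoate | COC(=O)CC(C)(C)C=O | intermediate
4 | methyl (4Z)-3,3-dimethyl-6-(trimethylsilyl)hex-4-enoate | COC(=O)CC(C)(C)/C=C\C[Si](C)(C)C | intermediate
5 | (4Z)-3,3-dimethyl-6-(trimethylsilyl)hex-4-enoic acid | OC(=O)CC(C)(C)/C=C\C[Si](C)(C)C | intermediate
6 | but-2-yn-1-ol | CC#CCO | starting material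
7 | sodium 2,2-bis(2-methoxyethoxy)-3-methyl-2,5-dihydro-1,2-oxaalumol-2-uide (cyclic alkenylalanate, not isolated) | CC1=CCO[Al-]1(OCCOC)OCCOC.[Na+] | intermediate
8 | (2Z)-3-bromobut-2-en-1-ol | C/C(Br)=C/CO | intermediate
9 | (2Z)-3-bromobut-2-en-1-yl (4Z)-3,3-dimethyl-6-(trimethylsilyl)hex-4-enoate | C/C(Br)=C/COC(=O)CC(C)(C)/C=C\C[Si](C)(C)C | intermediate
10 | (2Z)-3-bromobut-2-en-1-yl (2RS,4Z)-3,3-dimethyl-2-(phenylsulfonyl)-6-(trimethylsilyl)hex-4-enoate | C/C(Br)=C/COC(=O)C(S(=O)(=O)c1ccccc1)C(C)(C)/C=C\C[Si](C)(C)C | intermediate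
11 | {[(2Z,5RS,7Z)-2-bromo-6,6-dimethyl-9-(trimethylsilyl)nona-2,7-dien-5-yl]sulfonyl}benzene (not isolated) | C/C(Br)=C/CC(S(=O)(=O)c1ccccc1)C(C)(C)/C=C\C[Si](C)(C)C | intermediate
12 | {[(1RS,3S)-3-ethenyl-2,2,4-trimethylcyclohex-4-en-1-yl]sulfonyl}benzene | C=C[C@H]1C(C)=CCC(S(=O)(=O)c2ccccc2)C1(C)C | intermediate
13 | (6R)-6-ethenyl-1,5,5-trimethylcyclohex-1-ene | C=C[C@H]1C(C)=CCCC1(C)C | intermediate
14 | but-3-en-2-one | CC(=O)C=C | starting material
15 | (R)-α-ionone, (3E)-4-[(1R)-2,6,6-trimethylcyclohex-2-en-1-yl]but-3-en-2-one | CC(=O)/C=C/[C@H]1C(C)=CCCC1(C)C | intermediate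
16 | (1E,3RS)-3-methyl-1-[(1R)-2,6,6-trimethylcyclohex-2-en-1-yl]penta-1,4-dien-3-ol | C=CC(C)(O)/C=C/[C@H]1C(C)=CCCC1(C)C | intermediate
17 | {(2E,4E)-3-methyl-5-[(1R)-2,6,6-trimethylcyclohex-2-en-1-yl]penta-2,4-dien-1-yl}triphenylphosphonium bromide | C(/C=C(C)/C=C/[C@H]1C(C)=CCCC1(C)C)[P+](c1ccccc1)(c1ccccc1)c1ccccc1.[Br-] | intermediate
18 | (2E,6E)-farnesyl bromide, (2E,6E)-1-bromo-3,7,11-trimethyldodeca-2,6,10-triene | CC(C)=CCC/C(C)=C/CC/C(C)=C/CBr | starting material
19 | [(2E,6E)-3,7,11-trimethyldodeca-2,6,10-trien-1-yl]triphenylphosphonium bromide | CC(C)=CCC/C(C)=C/CC/C(C)=C/C[P+](c1ccccc1)(c1ccccc1)c1ccccc1.[Br-] | intermediate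
20 | (2E,4E,6E)-2,7-dimethylocta-2,4,6-trienedial | O=C/C(C)=C/C=C/C=C(C)/C=O | starting material
21 | (2E,4E,6E,8E,10E,14E)-2,7,11,15,19-pentamethylicosa-2,4,6,8,10,14,18-heptaenal | CC(C)=CCC/C(C)=C/CC/C(C)=C/C=C/C(C)=C/C=C/C=C(C)/C=O | intermediate
22 | (6R)-7',8'-dihydro-ε,ψ-carotene (α-zeacarotene) | CC(C)=CCC/C(C)=C/CC/C(C)=C/C=C/C(C)=C/C=C/C=C(C)/C=C/C=C(C)/C=C/[C@H]1C(C)=CCCC1(C)C | target

**Count**

Total steps: 14. Longest linear sequence: 11 steps (1, 2, 3, 5, 6, 7, 8, 9, 10, 11, 14).

**Steps most likely to fail**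

1. Step 7 (proposed new method). The two catalytic cycles may interfere: insertion into the C–Br bond before ionisation, or protonation of the carbanion instead of allylation. The Z geometry of the bromoalkene may be lost by syn–anti exchange of the allyl ligand, and the enantioface selection in the carbopalladation may be poor. The fallback uses known chemistry, sets out from 4 and returns at 12. Ester 4 is C-sulfonylated as in step 6 (LiN(iPr)2, PhSO2F) to methyl (2RS,4Z)-3,3-dimethyl-2-(phenylsulfonyl)-6-(trimethylsilyl)hex-4-enoate F1. Krapcho dealkoxycarbonylation (LiCl, wet DMSO, 140 °C) gives {[(3Z)-2,2-dimethyl-5-(trimethylsilyl)pent-3-en-1-yl]sulfonyl}benzene F2. Alcohol 8 is converted by the Appel reaction (CBr4, PPh3, CH2Cl2) into (2Z)-1,3-dibromobut-2-ene F3. Lithiation of F2 (n-BuLi, THF, −78 °C) and SN2 alkylation with F3 give 11, now isolated, without any η3-allyl species that could scramble the geometry. The silane-terminated Heck cyclisation is then run on 11 alone under the conditions of step 7 to give 12, so ligand and silver salt can be tuned free of the decarboxylation.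

2. Step 9. Metathesis at the hindered vinyl group may be slow, and ruthenium hydride may move double bonds into conjugation with loss of the C6 stereocentre. The fallback sets out from 13 and returns at 15. Hydrozirconation of the vinyl group with Cp2Zr(H)Cl and copper-catalysed acylation of the alkylzirconocene with acetyl chloride (CuBr·SMe2 cat.) give 4-[(1R)-2,6,6-trimethylcyclohex-2-en-1-yl]butan-2-one F4. Dehydrogenation with o-iodoxybenzoic acid and 4-methoxypyridine N-oxide in DMSO, which can place the new double bond only on the methylene side (C7=C8), gives 15.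

3. Step 6. Attack of the hindered enolate on sulfur may be slow, the amide base may dehydrobrominate the bromoalkene, and the allyl ester enolate may undergo Claisen rearrangement on warming. The fallback sets out from 4 and returns at 10. Sulfenylation of 4 (LiN(iPr)2, THF, −78 °C; PhSSPh) gives methyl (2RS,4Z)-3,3-dimethyl-2-(phenylsulfanyl)-6-(trimethylsilyl)hex-4-enoate F5. Saponification (LiOH) gives (2RS,4Z)-3,3-dimethyl-2-(phenylsulfanyl)-6-(trimethylsilyl)hex-4-enoic acid F6. Esterification with 8 (EDC·HCl, DMAP) gives (2Z)-3-bromobut-2-en-1-yl (2RS,4Z)-3,3-dimethyl-2-(phenylsulfanyl)-6-(trimethylsilyl)hex-4-enoate F7. Chemoselective oxidation of sulfur (H2O2, cat. (NH4)6Mo7O24·4H2O, EtOH, 0 °C) gives 10, so no strong base meets the bromoalkene.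

**Further compounds**

F1 | step 7 | methyl (2RS,4Z)-3,3-dimethyl-2-(phenylsulfonyl)-6-(trimethylsilyl)hex-4-enoate | COC(=O)C(S(=O)(=O)c1ccccc1)C(C)(C)/C=C\C[Si](C)(C)C
F2 | step 7 | {[(3Z)-2,2-dimethyl-5-(trimethylsilyl)pent-3-en-1-yl]sulfonyl}benzene | O=S(=O)(CC(C)(C)/C=C\C[Si](C)(C)C)c1ccccc1
F3 | step 7 | (2Z)-1,3-dibromobut-2-ene | C/C(Br)=C/CBr
F4 | step 9 | 4-[(1R)-2,6,6-trimethylcyclohex-2-en-1-yl]butan-2-one | CC(=O)CC[C@H]1C(C)=CCCC1(C)C
F5 | step 6 | methyl (2RS,4Z)-3,3-dimethyl-2-(phenylsulfanyl)-6-(trimethylsilyl)hex-4-enoate | COC(=O)C(Sc1ccccc1)C(C)(C)/C=C\C[Si](C)(C)C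
F6 | step 6 | (2RS,4Z)-3,3-dimethyl-2-(phenylsulfanyl)-6-(trimethylsilyl)hex-4-enoic acid | OC(=O)C(Sc1ccccc1)C(C)(C)/C=C\C[Si](C)(C)C
F7 | step 6 | (2Z)-3-bromobut-2-en-1-yl (2RS,4Z)-3,3-dimethyl-2-(phenylsulfanyl)-6-(trimethylsilyl)hex-4-enoate | C/C(Br)=C/COC(=O)C(Sc1ccccc1)C(C)(C)/C=C\C[Si](C)(C)C
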